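**Retrosynthetic overview**
1. The plan rests on the C8'–C9' bond (side chain numbered C1' = benzylic CH2 to C16'). Both carbons are allylic CH2 groups of E-trisubstituted alkenes (C6'=C7' and C10'=C11'), and the bond lies midway between the C5' acetoxy and C12' hydroxy carbinols. Cutting it gives the arene–C1'–C8' allylic bromide 15 (5'S, OSiEt3) and the C9'–C16' allylic phenyl sulfone 23 (12'R, OTBS), joined with reversed polarity at C9'.
2. Bromide 15: C5' comes from (R)-glycidol; C1'–C2' from Zr-catalysed methylalumination of alkyne 8 and Pd coupling with benzylic chloride 5 (made from 4-methoxy-2-methylphenol); C6'=C7' from a stabilised Wittig reaction; then reduction and bromination.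
3. Sulfone 23: prenyl bromide and PhSO2Na, SeO2 oxidation to the E-enal, asymmetric allylboration (sets C12'), silylation, cross-metathesis to the prenyl terminus.
4. End game: Pd-catalysed hydride desulfonylation, Et3Si off and acetate on at C5', TBS off at C12', oxidative demethylation to the quinone, reduction to the hydroquinone.
5. Rings: none is formed; the benzene ring is bought with 1 and is the only ring throughout.

Key step: step 17

Assumption: (R)-glycidol, Ph3P=C(CH3)CO2Et and (+)-Ipc2BOMe (the antipode made from (−)-α-pinene) are taken as commercial; primed locants refer to the side chain as numbered above; TBS = tert-butyldimethylsilyl.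

**Benzylic chloride 5**

Step 1
Reactants: 1 4-methoxy-2-methylphenol
Product: 2 2-hydroxy-5-methoxy-3-methylbenzaldehyde
Conditions: MgCl2, Et3N, (CH2O)n, MeCN, reflux; then aq HCl
Reagents that add atoms: paraformaldehyde (formaldehyde), C=O
Why: Magnesium phenoxide-directed ortho-formylation (Casnati–Skattebøl reaction) delivers formaldehyde to the only free ortho position, the para position being blocked by methoxy, and a second formaldehyde oxidises the benzylic alkoxide to the aldehyde by hydride transfer.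

Step 2
Reactants: 2 2-hydroxy-5-methoxy-3-methylbenzaldehyde
Product: 3 2,5-dimethoxy-3-methylbenzaldehyde
Conditions: MeI, K2CO3, DMF, rt
Reagents that add atoms: iodomethane, CI
Why: Williamson O-methylation of the phenol installs the hydroquinone dimethyl ether, which is inert to every organometallic step that follows.

Step 3
Reactants: 3 2,5-dimethoxy-3-methylbenzaldehyde
Product: 4 (2,5-dimethoxy-3-methylphenyl)methanol
Conditions: NaBH4, MeOH, 0 °C
Reagents that add atoms: none
Why: Borohydride reduction of the aryl aldehyde gives the benzylic alcohol and leaves the aryl ethers untouched.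

Step 4
Reactants: 4 (2,5-dimethoxy-3-methylphenyl)methanol
Product: 5 1-(chloromethyl)-2,5-dimethoxy-3-methylbenzene
Conditions: SOCl2, CH2Cl2, 0 °C to rt
Reagents that add atoms: thionyl chloride, O=S(Cl)Cl
Why: Chlorodehydroxylation through the chlorosulfite is facile for an electron-rich benzylic alcohol and gives the electrophile for the cross-coupling.

**Bromide 15 (arene–C1'–C8')**

Step 5
Reactants: 6 (R)-glycidol
Product: 7 (S)-pent-4-yne-1,2-diol
Conditions: LiC≡CH·H2NCH2CH2NH2 (3 equiv), DMSO, 0 °C to rt; then H2O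
Reagents that add atoms: lithium acetylide–ethylenediamine complex, [Li]C#C.NCCN
Why: SN2 opening of the epoxide at its terminal carbon by acetylide leaves the stereocentre untouched (the descriptor changes from R to S only through CIP priorities), and the Payne rearrangement of glycidol alkoxide is degenerate, so the future C5' configuration cannot be lost.

Step 6
Reactants: 7 (S)-pent-4-yne-1,2-diol
Product: 8 (S)-4,5-bis(triethylsilyloxy)pent-1-yne
Conditions: Et3SiCl (2.4 equiv), imidazole, DMF, 0 °C to rt
Reagents that add atoms: chlorotriethylsilane, CC[Si](Cl)(CC)CC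
Why: Imidazole-promoted silylation caps both hydroxyls with the same group, which is differentiated later by the primary/secondary difference.

Step 7
Reactants: 8 (S)-4,5-bis(triethylsilyloxy)pent-1-yne; 5 1-(chloromethyl)-2,5-dimethoxy-3-methylbenzene
Product: 10 (2E,5S)-1-(2,5-dimethoxy-3-methylphenyl)-3-methyl-5,6-bis(triethylsilyloxy)hex-2-ene, via alkenyl(dimethyl)alane 9 (not isolated)
Conditions: Me3Al (2.5 equiv), Cp2ZrCl2 (0.25 equiv), CH2Cl2, 0 °C to rt; volatiles removed; then 5, Pd(PPh3)4 (5 mol %), THF, rt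
Reagents that add atoms: trimethylaluminium, C[Al](C)C (methyl on C3'; aluminium in 9 only)
Why: Zirconium-catalysed syn-methylalumination (Negishi carboalumination) of the terminal alkyne puts methyl on C3' and aluminium on C2' cis to it, and palladium-catalysed cross-coupling of the alkenylalane with the benzylic chloride proceeds with retention, so the C2'=C3' alkene should form as the E isomer.

Step 8
Reactants: 10 (2E,5S)-1-(2,5-dimethoxy-3-methylphenyl)-3-methyl-5,6-bis(triethylsilyloxy)hex-2-ene
Product: 11 (2S,4E)-6-(2,5-dimethoxy-3-methylphenyl)-4-methyl-2-(triethylsilyloxy)hex-4-enal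
Conditions: (COCl)2 (4 equiv), DMSO (8 equiv), CH2Cl2, −78 °C, then −40 °C, 30 min; Et3N, −78 °C to rt
Reagents that add atoms: none
Why: Under Swern conditions chlorodimethylsulfonium chloride cleaves the unhindered primary triethylsilyl ether and oxidises it directly to the aldehyde while the secondary silyl ether stays, a known selective oxidative desilylation.

Step 9
Reactants: 11 (2S,4E)-6-(2,5-dimethoxy-3-methylphenyl)-4-methyl-2-(triethylsilyloxy)hex-4-enal
Product: 12 ethyl (2E,4S,6E)-8-(2,5-dimethoxy-3-methylphenyl)-2,6-dimethyl-4-(triethylsilyloxy)octa-2,6-dienoate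
Conditions: Ph3P=C(CH3)CO2Et, CH2Cl2, rt
Reagents that add atoms: ethyl 2-(triphenylphosphoranylidene)propanoate, CCOC(=O)C(C)=P(c1ccccc1)(c1ccccc1)c1ccccc1
Why: Wittig olefination with the α-methyl stabilised ylide should give the E-configured C6'=C7' alkene and is neutral enough not to epimerise the α-silyloxy aldehyde.

Step 10
Reactants: 12 ethyl (2E,4S,6E)-8-(2,5-dimethoxy-3-methylphenyl)-2,6-dimethyl-4-(triethylsilyloxy)octa-2,6-dienoate
Product: 13 (2E,4S,6E)-8-(2,5-dimethoxy-3-methylphenyl)-2,6-dimethyl-4-(triethylsilyloxy)octa-2,6-dien-1-ol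
Conditions: i-Bu2AlH (2.2 equiv), CH2Cl2, −78 °C; aq KNaC4H4O6
Reagents that add atoms: none
Why: 1,2-Reduction of the enoate by the aluminium hydride at low temperature gives the C8' allylic alcohol without touching silyl or aryl ethers.

Step 11
Reactants: 13 (2E,4S,6E)-8-(2,5-dimethoxy-3-methylphenyl)-2,6-dimethyl-4-(triethylsilyloxy)octa-2,6-dien-1-ol
Product: 15 (2E,4S,6E)-1-bromo-8-(2,5-dimethoxy-3-methylphenyl)-2,6-dimethyl-4-(triethylsilyloxy)octa-2,6-diene (C8' bromide), via allylic methanesulfonate 14 (not isolated)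
Conditions: MsCl, Et3N, THF, −40 °C; then LiBr, THF, 0 °C; used at once
Reagents that add atoms: LiBr, [Li+].[Br-]; methanesulfonyl chloride, CS(=O)(=O)Cl (in 14 only)
Why: Mesylation followed by SN2 displacement with bromide converts the primary allylic alcohol into the bromide under non-acidic conditions, without allylic transposition or loss of the silyl ether.

**Sulfone 23 (C9'–C16')**

Step 12
Reactants: 16 prenyl bromide; 17 sodium benzenesulfinate
Product: 18 (3-methylbut-2-en-1-yl) phenyl sulfone
Conditions: DMF, rt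
Reagents that add atoms: none
Why: S-Alkylation of the sulfinate by the primary allylic bromide (SN2) gives the sulfone.

Step 13
Reactants: 18 (3-methylbut-2-en-1-yl) phenyl sulfone
Product: 19 (E)-2-methyl-4-(phenylsulfonyl)but-2-enal
Conditions: SeO2 (1.2 equiv), 1,4-dioxane, 80 °C
Reagents that add atoms: selenium dioxide, O=[Se]=O
Why: Selenium dioxide allylic oxidation (ene reaction then [2,3]-sigmatropic shift) selects the E-methyl group of the trisubstituted alkene and carries it on to the E-enal.

Step 14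
Reactants: 19 (E)-2-methyl-4-(phenylsulfonyl)but-2-enal
Product: 21 (4R,5E)-5-methyl-7-(phenylsulfonyl)hepta-1,5-dien-4-ol, via diisopinocampheylborinate ester 20 (not isolated)
Conditions: (+)-Ipc2BOMe, CH2=CHCH2MgBr, Et2O, 0 °C to rt; then 19, −78 °C; then NaBO3·4H2O, THF–H2O, rt
Reagents that add atoms: allylmagnesium bromide, C=CC[Mg]Br (allyl group, relayed through boron); (+)-B-methoxydiisopinocampheylborane, COB([C@H]1C[C@H]2C[C@@H]([C@@H]1C)C2(C)C)[C@H]1C[C@H]2C[C@@H]([C@@H]1C)C2(C)C (boron and isopinocampheyl groups in 20 only)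
Why: Brown asymmetric allylboration through a chair Zimmerman–Traxler transition state, in which the isopinocampheyl groups from (−)-α-pinene direct allyl to the Re face of the aldehyde, should set the carbinol (future C12') as R, and the non-basic borane and mild perborate work-up spare the acidic allylic sulfone.

Step 15
Reactants: 21 (4R,5E)-5-methyl-7-(phenylsulfonyl)hepta-1,5-dien-4-ol
Product: 22 tert-butyl{[(4R,5E)-5-methyl-7-(phenylsulfonyl)hepta-1,5-dien-4-yl]oxy}dimethylsilane
Conditions: TBSCl, imidazole, DMF, rt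
Reagents that add atoms: tert-butyldimethylsilyl chloride, CC(C)(C)[Si](C)(C)Cl
Why: Imidazole-promoted silylation protects the C12' carbinol with a group that is more robust than the triethylsilyl ether at C5', which is what later confines acetylation to C5'.

Step 16
Reactants: 22 tert-butyl{[(4R,5E)-5-methyl-7-(phenylsulfonyl)hepta-1,5-dien-4-yl]oxy}dimethylsilane
Product: 23 tert-butyl{[(2E,4R)-3,7-dimethyl-1-(phenylsulfonyl)octa-2,6-dien-4-yl]oxy}dimethylsilane (C9' sulfone)
Conditions: 2-methylbut-2-ene (excess), second-generation Grubbs catalyst (H2IMes)(PCy3)Cl2Ru=CHPh (5 mol %), CH2Cl2, 40 °C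
Reagents that add atoms: 2-methylbut-2-ene, CC=C(C)C
Why: Olefin cross-metathesis with excess 2-methylbut-2-ene converts the monosubstituted alkene into the prenyl terminus (C14'=C15'), the hindered trisubstituted alkene next to the sulfone being inert to the ruthenium carbene.

**Union**

Step 17
Reactants: 23 tert-butyl{[(2E,4R)-3,7-dimethyl-1-(phenylsulfonyl)octa-2,6-dien-4-yl]oxy}dimethylsilane; 15 (2E,4S,6E)-1-bromo-8-(2,5-dimethoxy-3-methylphenyl)-2,6-dimethyl-4-(triethylsilyloxy)octa-2,6-diene
Product: 25 (2E,5S,6E,10E,12R)-12-(tert-butyldimethylsilyloxy)-1-(2,5-dimethoxy-3-methylphenyl)-3,7,11,15-tetramethyl-9-(phenylsulfonyl)-5-(triethylsilyloxy)hexadeca-2,6,10,14-tetraene (both C9' epimers), via C9'-lithiated sulfone 24 (not isolated)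
Conditions: n-BuLi (1.05 equiv), THF, −78 °C, 30 min; then 15, THF–DMPU, −78 to −50 °C; aq NH4Cl
Reagents that add atoms: n-BuLi, [Li]CCCC (lithium in 24 only)
Why: Deprotonation at C9', the one position acidified by both the sulfonyl group and the C10'=C11' alkene, gives a sulfonyl-stabilised allyl anion that displaces bromide from the primary allylic carbon C8' of 15 in a direct SN2 sense, so the C8'–C9' bond forms without transposing either alkene and both E geometries are carried through. The closest known reaction type is the Julia-type coupling of lithiated allylic sulfones with allylic halides used to assemble polyprenyl chains. No ring is closed, and the one new stereocentre, C9', forms without control and is erased when the sulfonyl group is removed in step 18. The step needs α- over γ-alkylation of the ambident anion and SN2 over SN2' attack on the bromide: charge localisation next to sulfur and the fully substituted γ-carbon C11' secure the first, and the unhindered primary C8' set against the C5'-branched C6' secures the second. Keeping the lithium anion at −78 °C holds back vinylogous loss of the C12' silyloxy group, and the two carbinol centres, remote from the reacting carbons, stay 5'S and 12'R.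

**End game**

Step 18
Reactants: 25 full-skeleton C9' phenyl sulfone
Product: 26 (2E,5S,6E,10E,12R)-12-(tert-butyldimethylsilyloxy)-1-(2,5-dimethoxy-3-methylphenyl)-3,7,11,15-tetramethyl-5-(triethylsilyloxy)hexadeca-2,6,10,14-tetraene
Conditions: PdCl2(dppp) (10 mol %), LiBHEt3 (2.5 equiv), THF, 0 °C
Reagents that add atoms: none
Why: Zerovalent palladium formed from PdCl2(dppp) ionises the allylic sulfone to a π-allyl complex and hydride from LiBHEt3 is delivered to the less substituted terminus C9', the known palladium-catalysed reductive desulfonylation that should leave the C10'=C11' alkene in place and E.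

Step 19
Reactants: 26 bis-silyl ether
Product: 27 (2E,5S,6E,10E,12R)-12-(tert-butyldimethylsilyloxy)-1-(2,5-dimethoxy-3-methylphenyl)-3,7,11,15-tetramethylhexadeca-2,6,10,14-tetraen-5-ol
Conditions: PPTS (0.2 equiv), MeOH–CH2Cl2 (1:1), 0 °C
Reagents that add atoms: none
Why: Mild acid-catalysed methanolysis removes the triethylsilyl ether much faster than the bulkier tert-butyldimethylsilyl ether, so only the C5' hydroxyl is freed.

Step 20
Reactants: 27 C5' alcohol
Product: 28 (2E,5S,6E,10E,12R)-12-(tert-butyldimethylsilyloxy)-1-(2,5-dimethoxy-3-methylphenyl)-3,7,11,15-tetramethylhexadeca-2,6,10,14-tetraen-5-yl acetate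
Conditions: Ac2O, pyridine, DMAP (cat.), CH2Cl2, 0 °C to rt
Reagents that add atoms: acetic anhydride, CC(=O)OC(C)=O
Why: DMAP-catalysed acylation of the only free hydroxyl places the acetate at C5' with retention, since the C–O bond is not touched.

Step 21
Reactants: 28 C5' acetate
Product: 29 (2E,5S,6E,10E,12R)-1-(2,5-dimethoxy-3-methylphenyl)-12-hydroxy-3,7,11,15-tetramethylhexadeca-2,6,10,14-tetraen-5-yl acetate
Conditions: HF·pyridine, pyridine, THF, 0 °C to rt
Reagents that add atoms: none
Why: Pyridine-buffered fluoride desilylation removes the remaining silyl ether without cleaving or ionising the allylic acetate.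

Step 22
Reactants: 29 dimethyl ether of the target
Product: 30 2-[(2E,5S,6E,10E,12R)-5-acetoxy-12-hydroxy-3,7,11,15-tetramethylhexadeca-2,6,10,14-tetraen-1-yl]-6-methylcyclohexa-2,5-diene-1,4-dione
Conditions: (NH4)2Ce(NO3)6 (2.5 equiv), MeCN–H2O (2:1), 0 °C, 20 min
Reagents that add atoms: water, O
Why: Oxidative demethylation of the para-dimethoxyarene by two one-electron oxidations with tetravalent cerium, water adding to the radical cation and methanol leaving, should give the para-quinone faster than the alkenes or the carbinol are attacked.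

Step 23
Reactants: 30 quinone
Product: 31 2-[(2E,5S,6E,10E,12R)-5-acetoxy-12-hydroxy-3,7,11,15-tetramethylhexadeca-2,6,10,14-tetraen-1-yl]-6-methylbenzene-1,4-diol (target, CNP0252507.1)
Conditions: Na2S2O4, Et2O–H2O, rt, under argon
Reagents that add atoms: none
Why: Dithionite reduces the quinone to the hydroquinone by two-electron, two-proton transfer under near-neutral two-phase conditions that leave the ester and alkenes alone.

**Compound list**
1 | 4-methoxy-2-methylphenol | Cc1cc(OC)ccc1O | starting material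
2 | 2-hydroxy-5-methoxy-3-methylbenzaldehyde | O=Cc1cc(OC)cc(C)c1O | intermediate
3 | 2,5-dimethoxy-3-methylbenzaldehyde | O=Cc1cc(OC)cc(C)c1OC | intermediate
4 | (2,5-dimethoxy-3-methylphenyl)methanol | OCc1cc(OC)cc(C)c1OC | intermediate
5 | 1-(chloromethyl)-2,5-dimethoxy-3-methylbenzene | ClCc1cc(OC)cc(C)c1OC | intermediate
6 | (R)-glycidol | OC[C@@H]1CO1 | starting material
7 | (S)-pent-4-yne-1,2-diol | OC[C@@H](O)CC#C | intermediate
8 | (S)-4,5-bis(triethylsilyloxy)pent-1-yne | CC[Si](CC)(CC)OC[C@@H](O[Si](CC)(CC)CC)CC#C | intermediate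
9 | dimethyl[(1E,4S)-2-methyl-4,5-bis(triethylsilyloxy)pent-1-enyl]alane | C[Al](C)/C=C(\C)C[C@H](O[Si](CC)(CC)CC)CO[Si](CC)(CC)CC | intermediate (not isolated)
10 | (2E,5S)-1-(2,5-dimethoxy-3-methylphenyl)-3-methyl-5,6-bis(triethylsilyloxy)hex-2-ene | CC[Si](CC)(CC)OC[C@@H](O[Si](CC)(CC)CC)C/C(C)=C/Cc1cc(OC)cc(C)c1OC | intermediate
11 | (2S,4E)-6-(2,5-dimethoxy-3-methylphenyl)-4-methyl-2-(triethylsilyloxy)hex-4-enal | O=C[C@@H](O[Si](CC)(CC)CC)C/C(C)=C/Cc1cc(OC)cc(C)c1OC | intermediate
12 | ethyl (2E,4S,6E)-8-(2,5-dimethoxy-3-methylphenyl)-2,6-dimethyl-4-(triethylsilyloxy)octa-2,6-dienoate | CCOC(=O)/C(C)=C/[C@@H](O[Si](CC)(CC)CC)C/C(C)=C/Cc1cc(OC)cc(C)c1OC | intermediate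
13 | (2E,4S,6E)-8-(2,5-dimethoxy-3-methylphenyl)-2,6-dimethyl-4-(triethylsilyloxy)octa-2,6-dien-1-ol | OC/C(C)=C/[C@@H](O[Si](CC)(CC)CC)C/C(C)=C/Cc1cc(OC)cc(C)c1OC | intermediate
14 | methanesulfonate of 13 | CS(=O)(=O)OC/C(C)=C/[C@@H](O[Si](CC)(CC)CC)C/C(C)=C/Cc1cc(OC)cc(C)c1OC | intermediate (not isolated)
15 | (2E,4S,6E)-1-bromo-8-(2,5-dimethoxy-3-methylphenyl)-2,6-dimethyl-4-(triethylsilyloxy)octa-2,6-diene (arene–C1'–C8' bromide, 5'S) | BrC/C(C)=C/[C@@H](O[Si](CC)(CC)CC)C/C(C)=C/Cc1cc(OC)cc(C)c1OC | intermediate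
16 | prenyl bromide | CC(C)=CCBr | starting material
17 | sodium benzenesulfinate | [Na+].[O-]S(=O)c1ccccc1 | starting material
18 | (3-methylbut-2-en-1-yl) phenyl sulfone | CC(C)=CCS(=O)(=O)c1ccccc1 | intermediate
19 | (E)-2-methyl-4-(phenylsulfonyl)but-2-enal | O=C/C(C)=C/CS(=O)(=O)c1ccccc1 | intermediate
20 | (4R,5E)-5-methyl-7-(phenylsulfonyl)hepta-1,5-dien-4-yl bis[(+)-isopinocampheyl]borinate | O=S(=O)(C/C=C(\C)[C@H](OB([C@H]1C[C@H]2C[C@@H]([C@@H]1C)C2(C)C)[C@H]1C[C@H]2C[C@@H]([C@@H]1C)C2(C)C)CC=C)c1ccccc1 | intermediate (not isolated)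
21 | (4R,5E)-5-methyl-7-(phenylsulfonyl)hepta-1,5-dien-4-ol | O=S(=O)(C/C=C(\C)[C@H](O)CC=C)c1ccccc1 | intermediate
22 | tert-butyl{[(4R,5E)-5-methyl-7-(phenylsulfonyl)hepta-1,5-dien-4-yl]oxy}dimethylsilane | O=S(=O)(C/C=C(\C)[C@H](O[Si](C)(C)C(C)(C)C)CC=C)c1ccccc1 | intermediate
23 | tert-butyl{[(2E,4R)-3,7-dimethyl-1-(phenylsulfonyl)octa-2,6-dien-4-yl]oxy}dimethylsilane (C9'–C16' sulfone, 12'R) | O=S(=O)(C/C=C(\C)[C@H](O[Si](C)(C)C(C)(C)C)CC=C(C)C)c1ccccc1 | intermediate
24 | C9'-lithio derivative of 23 | [Li]C(/C=C(\C)[C@H](O[Si](C)(C)C(C)(C)C)CC=C(C)C)S(=O)(=O)c1ccccc1 | intermediate (not isolated)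
25 | (2E,5S,6E,10E,12R)-12-(tert-butyldimethylsilyloxy)-1-(2,5-dimethoxy-3-methylphenyl)-3,7,11,15-tetramethyl-9-(phenylsulfonyl)-5-(triethylsilyloxy)hexadeca-2,6,10,14-tetraene, both C9' epimers | O=S(=O)(c1ccccc1)C(C/C(C)=C/[C@@H](O[Si](CC)(CC)CC)C/C(C)=C/Cc1cc(OC)cc(C)c1OC)/C=C(\C)[C@H](O[Si](C)(C)C(C)(C)C)CC=C(C)C | intermediate
26 | (2E,5S,6E,10E,12R)-12-(tert-butyldimethylsilyloxy)-1-(2,5-dimethoxy-3-methylphenyl)-3,7,11,15-tetramethyl-5-(triethylsilyloxy)hexadeca-2,6,10,14-tetraene | CC[Si](CC)(CC)O[C@H](/C=C(\C)CC/C=C(\C)[C@H](O[Si](C)(C)C(C)(C)C)CC=C(C)C)C/C(C)=C/Cc1cc(OC)cc(C)c1OC | intermediate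
27 | (2E,5S,6E,10E,12R)-12-(tert-butyldimethylsilyloxy)-1-(2,5-dimethoxy-3-methylphenyl)-3,7,11,15-tetramethylhexadeca-2,6,10,14-tetraen-5-ol | O[C@H](/C=C(\C)CC/C=C(\C)[C@H](O[Si](C)(C)C(C)(C)C)CC=C(C)C)C/C(C)=C/Cc1cc(OC)cc(C)c1OC | intermediate
28 | (2E,5S,6E,10E,12R)-12-(tert-butyldimethylsilyloxy)-1-(2,5-dimethoxy-3-methylphenyl)-3,7,11,15-tetramethylhexadeca-2,6,10,14-tetraen-5-yl acetate | CC(=O)O[C@H](/C=C(\C)CC/C=C(\C)[C@H](O[Si](C)(C)C(C)(C)C)CC=C(C)C)C/C(C)=C/Cc1cc(OC)cc(C)c1OC | intermediate
29 | (2E,5S,6E,10E,12R)-1-(2,5-dimethoxy-3-methylphenyl)-12-hydroxy-3,7,11,15-tetramethylhexadeca-2,6,10,14-tetraen-5-yl acetate | CC(=O)O[C@H](/C=C(\C)CC/C=C(\C)[C@H](O)CC=C(C)C)C/C(C)=C/Cc1cc(OC)cc(C)c1OC | intermediate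
30 | 2-[(2E,5S,6E,10E,12R)-5-acetoxy-12-hydroxy-3,7,11,15-tetramethylhexadeca-2,6,10,14-tetraen-1-yl]-6-methylcyclohexa-2,5-diene-1,4-dione | CC(=O)O[C@H](/C=C(\C)CC/C=C(\C)[C@H](O)CC=C(C)C)C/C(C)=C/CC1=CC(=O)C=C(C)C1=O | intermediate
31 | 2-[(2E,5S,6E,10E,12R)-5-acetoxy-12-hydroxy-3,7,11,15-tetramethylhexadeca-2,6,10,14-tetraen-1-yl]-6-methylbenzene-1,4-diol | CC(=O)O[C@H](/C=C(\C)CC/C=C(\C)[C@H](O)CC=C(C)C)C/C(C)=C/Cc1cc(O)cc(C)c1O | target

**Step count**
Total: 23 steps. Longest linear sequence: 16 steps (from 1: steps 1–4, 7–11, 17–23).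

**Steps most likely to fail**

Step 17 (key union). Before it is alkylated, the lithiated sulfone may shed the C12' silanolate by vinylogous β-elimination to a sulfonyl diene. Slow alkylation may also allow proton exchange between product and anion and hence double alkylation. Fallback: run the union through a dianion in which the C12' oxygen is an alkoxide and cannot leave. Setting out from 21, cross-metathesis with 2-methylbut-2-ene (second-generation Grubbs catalyst) gives the free carbinol sulfone (2E,4R)-3,7-dimethyl-1-(phenylsulfonyl)octa-2,6-dien-4-ol F1. Two equivalents of n-BuLi in THF at −78 °C give its O,C-dilithio derivative F2, which is alkylated at carbon by 15 to the C12'-hydroxy coupled sulfone F3. Silylation with TBSCl and imidazole returns to the route at 25.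

Step 7 (methylalumination and benzylation in one flask). Transfer of the hindered alkenyl group from aluminium to palladium may be slow relative to homocoupling of the electron-rich benzylic chloride or protodealumination. The Lewis-acidic aluminium residues may also strip a triethylsilyl ether during the long one-pot sequence. Fallback: invert the roles of the coupling partners. Setting out from 8, the same methylalumination is quenched with iodine at −30 °C to give the isolable (1E,4S)-1-iodo-2-methyl-4,5-bis(triethylsilyloxy)pent-1-ene F4. Chloride 5 is converted with zinc dust and LiCl in THF into (2,5-dimethoxy-3-methylbenzyl)zinc chloride F5. Negishi coupling of the two with Pd(PPh3)4 in THF at rt returns to the route at 10.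

Step 22 (oxidative demethylation). In the strongly oxidising, acidic cerium medium the unprotected C12' allylic carbinol may be over-oxidised to the enone or ionised, which would erode the late-stage material. Fallback: oxidise while C12' is still silylated. Setting out from 28, (NH4)2Ce(NO3)6 in MeCN–H2O at 0 °C gives the C12'-silylated quinone F6. HF·pyridine in THF–pyridine then frees the hydroxyl and returns to the route at 30, after which step 23 follows unchanged.

**Further compounds**
F1 | step 17 | (2E,4R)-3,7-dimethyl-1-(phenylsulfonyl)octa-2,6-dien-4-ol | O=S(=O)(C/C=C(\C)[C@H](O)CC=C(C)C)c1ccccc1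
F2 | step 17 | O,C-dilithio derivative of F1 | [Li]C(/C=C(\C)[C@H](O[Li])CC=C(C)C)S(=O)(=O)c1ccccc1
F3 | step 17 | (2E,5S,6E,10E,12R)-1-(2,5-dimethoxy-3-methylphenyl)-3,7,11,15-tetramethyl-9-(phenylsulfonyl)-5-(triethylsilyloxy)hexadeca-2,6,10,14-tetraen-12-ol, both C9' epimers | O=S(=O)(c1ccccc1)C(C/C(C)=C/[C@@H](O[Si](CC)(CC)CC)C/C(C)=C/Cc1cc(OC)cc(C)c1OC)/C=C(\C)[C@H](O)CC=C(C)C
F4 | step 7 | (1E,4S)-1-iodo-2-methyl-4,5-bis(triethylsilyloxy)pent-1-ene | I/C=C(\C)C[C@H](O[Si](CC)(CC)CC)CO[Si](CC)(CC)CC
F5 | step 7 | (2,5-dimethoxy-3-methylbenzyl)zinc chloride | Cl[Zn]Cc1cc(OC)cc(C)c1OC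
F6 | step 22 | 2-[(2E,5S,6E,10E,12R)-5-acetoxy-12-(tert-butyldimethylsilyloxy)-3,7,11,15-tetramethylhexadeca-2,6,10,14-tetraen-1-yl]-6-methylcyclohexa-2,5-diene-1,4-dione | CC(=O)O[C@H](/C=C(\C)CC/C=C(\C)[C@H](O[Si](C)(C)C(C)(C)C)CC=C(C)C)C/C(C)=C/CC1=CC(=O)C=C(C)C1=O
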